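**One step short.** In a one-step world, target stays as made, and the way of adding starting material shows in the yield. These flasks have a further step: target turns into its isomer and back. The share of target in target plus isomer therefore loses its history, and the rate of that loss matters.

| setting | east | south-east | north-east | summer | autumn | spring | dawn |
|---|---|---|---|---|---|---|---|
| starting material | 10 mM | 10 mM | 10 mM | 10 mM | 10 mM (fed, over 25 min) | 10 mM (fed, over 25 min) | 10 mM (in portions, 4, over 25 min) |
| reagent | 1.3 equiv | 0.87 equiv | 2 equiv | 1.30 equiv | 1.30 equiv | 1.30 equiv | 1.30 equiv |
| protic impurity | 5 mM | 5 mM | 5 mM | 5.00 mM | 5.00 mM | 5.00 mM | 5.00 mM |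
| temperature | 75 °C | 90 °C | 75 °C | 90 °C | 90 °C |  | 90 °C |
| remark | run made earlier | run made earlier | run made earlier | everything together at the start | all else is in the flask from the start; the feed brings no volume worth counting | the addition at 60 °C, then warmed to 90 °C; the feed brings no volume worth counting | first portion at the start, last at 25 min |
| time |  |  |  | 40 min | 40 min | 40 min | 40 min |

- east (time / min: target / %, isomer of the product / %): 4.00: 0, 0; 8.00: 9, 2; 12.0: 13, 2; 25.0: 21, 9; 50.0: 20, 21
- south-east (time / min: target / %, isomer of the product / %): 4.00: 9, 1; 10.0: 13, 7; 20.0: 7, 14; 30.0: 13, 21; 40.0: 8, 24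
- north-east (time / min: target / %, isomer of the product / %): 6.00: 10, 4; 12.0: 18, 4; 25.0: 23, 11; 40.0: 26, 23; 80.0: 17, 37

(scatter of a reading: 2 percentage points)

* the flask that comes out highest in share of target in target plus isomer of the product, or "all alike" when all lie within 1.5 percentage points (summer / autumn / spring / dawn / all alike)
* share of target in target plus isomer of the product at the end, summer
* share of target in target plus isomer of the product at the end, autumn
* share of target in target plus isomer of the product at the end, spring
* share of target in target plus isomer of the product at the end, dawn

**The floor.** The south-east run, at 90 °C, ends with a share of 25.0% at 40.0 min. This reading is taken as the floor, the share under thermodynamic control. Earlier the same run reads 65.0% at 10.0 min and 33.3% at 20.0 min. The excess over the floor thus decays with a relaxation time of 6.38 min. This is a rough reading, since each value scatters by 2 percentage points.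

**Turned round.** For equal flasks, the newest product must be forgotten to within 1.5 points. Fresh product is pure target, so its excess must shrink from 75.0% to that margin. The time this takes is the memory time, the relaxation time multiplied by the logarithm of that ratio: 24.9 min. A feed ending at 25 min leaves 15.0 min, less than the memory time. So this reckoning expects the flasks to differ, but it ranks none of them. It commits to no share for each flask.

**The forecast.** It names spring, with 29% for summer, 40% for autumn, 58% for spring and 41% for dawn, on the ground that “the end share depends on how late the product forms”.

**The flask.** Spring comes highest at 42.3%, 16 points below the forecast, with summer at 29.8%, autumn at 34.9% and dawn at 35.5%. Spring's feed ends 15.0 min before the end, less than the memory time of 24.9 min, and at 40.0 min spring still holds 29.0% of its starting material. At 400 min, far beyond the memory time, spring holds 0% starting material and shows 26.3%, and summer shows 26.3%.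

    starting material + reagent → intermediate (k = 0.0600 L mol⁻¹ s⁻¹, Ea = 50.0 kJ mol⁻¹)
    intermediate → target (k = 0.0290 s⁻¹, Ea = 84.0 kJ mol⁻¹)
    target ⇌ isomer of the product (K = 2.80, k = 0.00220 s⁻¹, Ea = 108 kJ mol⁻¹, ΔH = −40.0 kJ mol⁻¹)
    starting material + protic impurity → quenched substrate (k = 0.200 L mol⁻¹ s⁻¹, Ea = 57.0 kJ mol⁻¹)
    intermediate → side product (k = 0.00380 s⁻¹, Ea = 110 kJ mol⁻¹)
    (constants at 90 °C)

(The runs were generated by integration with constants of no real substance; noise was put on by code.)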